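The octamer is cut at the two ether bonds between C4 of ring C and C1 of ring D. This gives a ring A–B–C dibromide core and two identical D–E biaryl phenols. No cross-coupling has to forge the tetra-ortho-substituted D–E axis, because ring E is assembled around an alkyne carbon already bonded to ring D. This exploits the substitution of ring E: C1 bears ring D and is flanked by oxygenated C2 and C6, with a third oxygen at C4. Heating a ring D silyl ynol ether with 3-ethoxycyclobutenone forges E1–E2 and E5–E6 and delivers the whole phloroglucinol ring in one operation. The precursor is a benzyloxy-trimethoxyphenyl triisopropylsiloxyalkyne.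

Key step: step 7

**Ring lettering**
- A is the terminal 3,5-dihydroxyphenoxy ring.
- B is the central ring, with aryloxy groups at B1, B2 and B3 and OH at B5.
- C is each of the two 2,6-dihydroxy rings, with C1–O–B and C4–O–D.
- D is each tetraoxygenated biaryl ring, with the ether oxygen at D1 and ring E at D5.
- E is each 2,4,6-trihydroxyphenyl ring.

Assumption: the SMILES carries no stereodescriptor and ring E is symmetric about each D–E bond, so the target is treated as achiral with no axis to control.

**Design notes**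
- The annulation partners and their product were checked atom by atom against the mechanism, and no structure needed correction.
- The ynol ether is made by oxidising the lithium acetylide. A homologation at a 2,6-dialkoxybenzoate would need attack on a shielded, electron-rich carbonyl.
- The phenol and the silyl ether that the annulation delivers are both converted to methyl ethers at once, for two reasons:
  - An aryl silyl ether would not last in hot phosphate or carbonate.
  - Two different ortho groups on ring E would make each D–E axis stereogenic, which would give diastereomers after the double coupling.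
- The annulation leaves an ethyl ether at E4 that only a Lewis acid removes. Methyl is therefore the permanent group everywhere, and all nineteen alkyl groups fall together at the end.
- Benzyl is kept only for D1, the one oxygen that must be freed early.
- Every copper coupling pairs a di-ortho-substituted phenol with an unhindered aryl partner.
- The hindered B–O–C bonds are made by SNAr.

Step 1
Reactants: 1 2,4,6-trimethoxybenzaldehyde
Product: 3 2,4,6-trimethoxyphenol, via aryl formate 2 (not isolated)
Conditions: 30% aq H2O2, cat. H2SO4, MeOH, rt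
Reagents that add atoms: hydrogen peroxide, OO
Why: Acid-catalysed Dakin oxidation, in which the hydroperoxide adduct of the very electron-rich aldehyde rearranges by aryl migration to formate 2, which methanol cleaves in the same pot.

Step 2
Reactants: 3 2,4,6-trimethoxyphenol
Product: 4 2-(benzyloxy)-1,3,5-trimethoxybenzene
Conditions: BnBr, K2CO3, DMF, rt to 50 °C
Reagents that add atoms: benzyl bromide, BrCc1ccccc1
Why: Williamson ether synthesis, which marks the D1 oxygen as the only one that can later be freed under neutral conditions.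

Step 3
Reactants: 4 2-(benzyloxy)-1,3,5-trimethoxybenzene
Product: 6 3-(benzyloxy)-2,4,6-trimethoxybenzaldehyde, via iminium salt 5 (not isolated)
Conditions: POCl3, DMF, 0 °C to rt; then ice–water
Reagents that add atoms: N,N-dimethylformamide, CN(C)C=O; water, O
Why: Vilsmeier–Haack formylation, in which the two free positions of 4 are equivalent by symmetry and strongly activated, so a single aldehyde should result after hydrolysis of 5.

Step 4
Reactants: 6 3-(benzyloxy)-2,4,6-trimethoxybenzaldehyde
Product: 7 2-(benzyloxy)-4-ethynyl-1,3,5-trimethoxybenzene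
Conditions: dimethyl (1-diazo-2-oxopropyl)phosphonate, K2CO3, MeOH–THF, rt
Reagents that add atoms: dimethyl (1-diazo-2-oxopropyl)phosphonate, COP(=O)(OC)C(=[N+]=[N-])C(C)=O
Why: Seyferth–Gilbert homologation with the Ohira–Bestmann reagent converts the aldehyde into the terminal alkyne under mild carbonate conditions that leave all ethers untouched.

Step 5
Reactants: 7 2-(benzyloxy)-4-ethynyl-1,3,5-trimethoxybenzene
Product: 10 {[3-(benzyloxy)-2,4,6-trimethoxyphenyl]ethynyloxy}triisopropylsilane, via lithium acetylide 8 (not isolated), via lithium ynolate 9 (not isolated)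
Conditions: n-BuLi, THF, −78 °C; LiOOt-Bu (from t-BuOOH and LiHMDS, THF, −78 °C), −78 to 0 °C; TIPSOTf, −78 °C to rt; Et3N-deactivated silica
Reagents that add atoms: tert-butyl hydroperoxide, CC(C)(C)OO; triisopropylsilyl trifluoromethanesulfonate, CC(C)[Si](OS(=O)(=O)C(F)(F)F)(C(C)C)C(C)C
Why: Oxidation of a lithium acetylide by lithium tert-butyl peroxide (oxygen transfer to carbon) gives ynolate 9, and the bulky silyl triflate traps it on oxygen and not on carbon to give a chromatographable siloxyalkyne.

Step 6
Reactants: 11 acetyl chloride; 12 ethoxyacetylene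
Product: 14 3-ethoxycyclobut-2-en-1-one, via ketene 13 (not isolated)
Conditions: 11 added slowly to 12 and Et3N, Et2O, 0 °C to rt
Reagents that add atoms: none
Why: Dehydrochlorination of 11 gives ketene 13, which undergoes the known [2+2] cycloaddition with the electron-rich alkyne, whose nucleophilic CH terminus bonds to the ketene carbonyl carbon.

Step 7
Reactants: 10 {[3-(benzyloxy)-2,4,6-trimethoxyphenyl]ethynyloxy}triisopropylsilane; 14 3-ethoxycyclobut-2-en-1-one
Product: 19 2-[3-(benzyloxy)-2,4,6-trimethoxyphenyl]-5-ethoxy-3-(triisopropylsilyloxy)phenol, via vinylketene 15 (not isolated), via vinylcyclobutenone 16 (not isolated), via dienylketene 17 (not isolated), via cyclohexadienone 18 (not isolated)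
Conditions: toluene (degassed), 110 °C, sealed tube, argon; 14 (1.5 equiv) added in portions
Reagents that add atoms: none
Why: Danheiser benzannulation in its siloxyalkyne form: 14 opens by a four-electron electrocyclic reaction to vinylketene 15, which adds to the alkyne of 10 in a [2+2] cycloaddition to give 16. Cyclobutenone 16 opens in turn to dienylketene 17, ring E closes by a six-electron electrocyclization that re-forms E2–E3 and gives dienone 18, and enolisation to the phenol makes the cascade irreversible. The one selectivity needed is the orientation of the [2+2] step: the silyloxy group polarises the alkyne so that its aryl-bearing carbon is the nucleophile and attacks the ketene carbonyl carbon, which puts ring D at E1 between OH (E2) and OSi (E6) with the ethoxy group para to it. The linear alkyne keeps the two ortho methoxy groups of ring D away from the reacting carbons, so the tetra-ortho-substituted biaryl arises without bond formation at a congested aryl centre. No stereocentre survives; the D–E axis of 19 is stereogenic only while E2 and E6 differ, 19 is racemic, and step 8 removes this element. Benzyl, methyl and silyl ethers are inert to neutral heating, and portionwise addition of 14 limits ketene dimerisation and O-acylation of 19.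

Step 8
Reactants: 19 2-[3-(benzyloxy)-2,4,6-trimethoxyphenyl]-5-ethoxy-3-(triisopropylsilyloxy)phenol
Product: 21 3-(benzyloxy)-4'-ethoxy-2,2',4,6,6'-pentamethoxybiphenyl, via resorcinol 20 (not isolated)
Conditions: TBAF, THF, 0 °C; then MeI, K2CO3, DMF, rt
Reagents that add atoms: iodomethane, CI
Why: Fluoride cleaves the aryl silyl ether and a double Williamson methylation of 20 follows, which makes ring E symmetric about the D–E bond and replaces a base-labile group before the copper coupling.

Step 9
Reactants: 21 3-(benzyloxy)-4'-ethoxy-2,2',4,6,6'-pentamethoxybiphenyl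
Product: 22 4'-ethoxy-2,2',4,6,6'-pentamethoxybiphenyl-3-ol
Conditions: H2 (1 atm), 10% Pd/C, EtOAc–MeOH, rt
Reagents that add atoms: none
Why: Catalytic hydrogenolysis cleaves only the benzyl ether, since methyl and ethyl aryl ethers are inert and no halogen is present in this fragment.

Step 10
Reactants: 23 2,6-difluoro-4-methoxybenzaldehyde; 24 4-bromo-2,6-dimethoxyphenol (2.2 equiv)
Product: 26 2,6-bis(4-bromo-2,6-dimethoxyphenoxy)-4-methoxybenzaldehyde, via monoether 25 (not isolated)
Conditions: K2CO3, DMSO, 110 °C, argon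
Reagents that add atoms: none
Why: Twofold nucleophilic aromatic substitution, in which each fluorine is ortho to the formyl group that stabilises the Meisenheimer adduct, a di-ortho-substituted phenoxide is well tolerated, and the unactivated C–Br bonds stay intact because no metal is present.

Step 11
Reactants: 26 2,6-bis(4-bromo-2,6-dimethoxyphenoxy)-4-methoxybenzaldehyde
Product: 28 2,6-bis(4-bromo-2,6-dimethoxyphenoxy)-4-methoxyphenol, via aryl formate 27 (not isolated)
Conditions: mCPBA, CH2Cl2, 0 °C to rt; aq Na2S2O3 wash; then cat. K2CO3, MeOH, rt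
Reagents that add atoms: 3-chloroperoxybenzoic acid, OOC(=O)c1cccc(Cl)c1
Why: Baeyer–Villiger (Dakin-type) oxidation, in which the electron-rich 2,6-diaryloxy-4-methoxyphenyl group migrates readily and excess peracid is destroyed before methanolysis of 27, so the oxidisable phenol 28 never meets the oxidant.

Step 12
Reactants: 28 2,6-bis(4-bromo-2,6-dimethoxyphenoxy)-4-methoxyphenol; 29 3,5-dimethoxyphenylboronic acid
Product: 30 1,3-bis(4-bromo-2,6-dimethoxyphenoxy)-2-(3,5-dimethoxyphenoxy)-5-methoxybenzene
Conditions: Cu(OAc)2, pyridine, 4 Å MS, CH2Cl2, dry air, rt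
Reagents that add atoms: none
Why: Chan–Lam O-arylation at room temperature joins di-ortho-substituted phenols to unhindered arylboronic acids and leaves aryl bromides untouched, which a hot Ullmann coupling at this stage would not.

Step 13
Reactants: 30 1,3-bis(4-bromo-2,6-dimethoxyphenoxy)-2-(3,5-dimethoxyphenoxy)-5-methoxybenzene; 22 4'-ethoxy-2,2',4,6,6'-pentamethoxybiphenyl-3-ol (2.3 equiv)
Product: 32 2-(3,5-dimethoxyphenoxy)-5-methoxy-1,3-bis{4-[(4'-ethoxy-2,2',4,6,6'-pentamethoxybiphenyl-3-yl)oxy]-2,6-dimethoxyphenoxy}benzene, via monocoupled bromide 31 (not isolated)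
Conditions: CuI, picolinic acid, K3PO4, DMSO, 100 °C, argon
Reagents that add atoms: none
Why: Twofold Ullmann diaryl ether synthesis with the picolinic acid ligand system suited to hindered phenols, in which the bromides of 30 carry no ortho substituent and every other group is an alkyl or aryl ether that withstands phosphate in hot DMSO.

Step 14
Reactants: 32 2-(3,5-dimethoxyphenoxy)-5-methoxy-1,3-bis{4-[(4'-ethoxy-2,2',4,6,6'-pentamethoxybiphenyl-3-yl)oxy]-2,6-dimethoxyphenoxy}benzene
Product: 33 CNP0227063.0
Conditions: BBr3 (excess), CH2Cl2, −78 °C to rt, argon; then H2O, 0 °C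
Reagents that add atoms: none
Why: Lewis acid dealkylation of aryl alkyl ethers, in which bromide attacks the methyl and ethyl carbons of the boron-complexed ethers while diaryl ether and biaryl bonds offer no such carbon, and the low temperature avoids acid-driven dibenzofuran closure between rings D and E.

Compound list
1 | 2,4,6-trimethoxybenzaldehyde | COc1cc(OC)c(C=O)c(OC)c1 | starting material
2 | 2,4,6-trimethoxyphenyl formate | COc1cc(OC)c(OC=O)c(OC)c1 | intermediate
3 | 2,4,6-trimethoxyphenol | COc1cc(OC)c(O)c(OC)c1 | intermediate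
4 | 2-(benzyloxy)-1,3,5-trimethoxybenzene | COc1cc(OC)c(OCc2ccccc2)c(OC)c1 | intermediate
5 | [3-(benzyloxy)-2,4,6-trimethoxybenzylidene]dimethylammonium dichlorophosphate | C[N+](C)=Cc1c(OC)cc(OC)c(OCc2ccccc2)c1OC.[O-]P(=O)(Cl)Cl | intermediate
6 | 3-(benzyloxy)-2,4,6-trimethoxybenzaldehyde | O=Cc1c(OC)cc(OC)c(OCc2ccccc2)c1OC | intermediate
7 | 2-(benzyloxy)-4-ethynyl-1,3,5-trimethoxybenzene | C#Cc1c(OC)cc(OC)c(OCc2ccccc2)c1OC | intermediate
8 | lithium [3-(benzyloxy)-2,4,6-trimethoxyphenyl]acetylide | [Li+].[C-]#Cc1c(OC)cc(OC)c(OCc2ccccc2)c1OC | intermediate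
9 | lithium [3-(benzyloxy)-2,4,6-trimethoxyphenyl]ethynolate | [Li+].[O-]C#Cc1c(OC)cc(OC)c(OCc2ccccc2)c1OC | intermediate
10 | {[3-(benzyloxy)-2,4,6-trimethoxyphenyl]ethynyloxy}triisopropylsilane | CC(C)[Si](OC#Cc1c(OC)cc(OC)c(OCc2ccccc2)c1OC)(C(C)C)C(C)C | intermediate
11 | acetyl chloride | CC(=O)Cl | starting material
12 | ethoxyacetylene | CCOC#C | starting material
13 | ketene | C=C=O | intermediate
14 | 3-ethoxycyclobut-2-en-1-one | CCOC1=CC(=O)C1 | intermediate
15 | 3-ethoxybuta-1,3-dien-1-one | C=C(OCC)C=C=O | intermediate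
16 | 2-[3-(benzyloxy)-2,4,6-trimethoxyphenyl]-4-(1-ethoxyvinyl)-3-(triisopropylsilyloxy)cyclobut-2-en-1-one (racemic) | CCOC(=C)C1C(=O)C(c2c(OC)cc(OC)c(OCc3ccccc3)c2OC)=C1O[Si](C(C)C)(C(C)C)C(C)C | intermediate
17 | 2-[3-(benzyloxy)-2,4,6-trimethoxyphenyl]-5-ethoxy-3-(triisopropylsilyloxy)hexa-1,3,5-trien-1-one (C2 and C5 cis on the central alkene) | C(/C(=C)OCC)=C(/C(=C=O)c1c(OC)cc(OC)c(OCc2ccccc2)c1OC)O[Si](C(C)C)(C(C)C)C(C)C | intermediate
18 | 2-[3-(benzyloxy)-2,4,6-trimethoxyphenyl]-5-ethoxy-3-(triisopropylsilyloxy)cyclohexa-2,4-dien-1-one | CCOC1=CC(O[Si](C(C)C)(C(C)C)C(C)C)=C(c2c(OC)cc(OC)c(OCc3ccccc3)c2OC)C(=O)C1 | intermediate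
19 | 2-[3-(benzyloxy)-2,4,6-trimethoxyphenyl]-5-ethoxy-3-(triisopropylsilyloxy)phenol (racemic about the D–E axis) | CCOc1cc(O)c(-c2c(OC)cc(OC)c(OCc3ccccc3)c2OC)c(O[Si](C(C)C)(C(C)C)C(C)C)c1 | intermediate
20 | 2-[3-(benzyloxy)-2,4,6-trimethoxyphenyl]-5-ethoxybenzene-1,3-diol | CCOc1cc(O)c(-c2c(OC)cc(OC)c(OCc3ccccc3)c2OC)c(O)c1 | intermediate
21 | 3-(benzyloxy)-4'-ethoxy-2,2',4,6,6'-pentamethoxybiphenyl | CCOc1cc(OC)c(-c2c(OC)cc(OC)c(OCc3ccccc3)c2OC)c(OC)c1 | intermediate
22 | 4'-ethoxy-2,2',4,6,6'-pentamethoxybiphenyl-3-ol | CCOc1cc(OC)c(-c2c(OC)cc(OC)c(O)c2OC)c(OC)c1 | intermediate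
23 | 2,6-difluoro-4-methoxybenzaldehyde | COc1cc(F)c(C=O)c(F)c1 | starting material
24 | 4-bromo-2,6-dimethoxyphenol | COc1cc(Br)cc(OC)c1O | starting material
25 | 2-(4-bromo-2,6-dimethoxyphenoxy)-6-fluoro-4-methoxybenzaldehyde | COc1cc(F)c(C=O)c(Oc2c(OC)cc(Br)cc2OC)c1 | intermediate
26 | 2,6-bis(4-bromo-2,6-dimethoxyphenoxy)-4-methoxybenzaldehyde | COc1cc(Oc2c(OC)cc(Br)cc2OC)c(C=O)c(Oc2c(OC)cc(Br)cc2OC)c1 | intermediate
27 | 2,6-bis(4-bromo-2,6-dimethoxyphenoxy)-4-methoxyphenyl formate | COc1cc(Oc2c(OC)cc(Br)cc2OC)c(OC=O)c(Oc2c(OC)cc(Br)cc2OC)c1 | intermediate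
28 | 2,6-bis(4-bromo-2,6-dimethoxyphenoxy)-4-methoxyphenol | COc1cc(Oc2c(OC)cc(Br)cc2OC)c(O)c(Oc2c(OC)cc(Br)cc2OC)c1 | intermediate
29 | 3,5-dimethoxyphenylboronic acid | COc1cc(OC)cc(B(O)O)c1 | starting material
30 | 1,3-bis(4-bromo-2,6-dimethoxyphenoxy)-2-(3,5-dimethoxyphenoxy)-5-methoxybenzene | COc1cc(OC)cc(Oc2c(Oc3c(OC)cc(Br)cc3OC)cc(OC)cc2Oc2c(OC)cc(Br)cc2OC)c1 | intermediate
31 | 1-(4-bromo-2,6-dimethoxyphenoxy)-2-(3,5-dimethoxyphenoxy)-3-{4-[(4'-ethoxy-2,2',4,6,6'-pentamethoxybiphenyl-3-yl)oxy]-2,6-dimethoxyphenoxy}-5-methoxybenzene | COc1cc(OC)cc(Oc2c(Oc3c(OC)cc(Oc4c(OC)cc(OC)c(-c5c(OC)cc(OCC)cc5OC)c4OC)cc3OC)cc(OC)cc2Oc2c(OC)cc(Br)cc2OC)c1 | intermediate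
32 | 2-(3,5-dimethoxyphenoxy)-5-methoxy-1,3-bis{4-[(4'-ethoxy-2,2',4,6,6'-pentamethoxybiphenyl-3-yl)oxy]-2,6-dimethoxyphenoxy}benzene (seventeen methyl and two ethyl ethers) | COc1cc(OC)cc(Oc2c(Oc3c(OC)cc(Oc4c(OC)cc(OC)c(-c5c(OC)cc(OCC)cc5OC)c4OC)cc3OC)cc(OC)cc2Oc2c(OC)cc(Oc3c(OC)cc(OC)c(-c4c(OC)cc(OCC)cc4OC)c3OC)cc2OC)c1 | intermediate
33 | CNP0227063.0, 2-(3,5-dihydroxyphenoxy)-5-hydroxy-1,3-bis{2,6-dihydroxy-4-[(2,2',4,4',6,6'-hexahydroxybiphenyl-3-yl)oxy]phenoxy}benzene | Oc1cc(O)cc(Oc2c(Oc3c(O)cc(Oc4c(O)cc(O)c(-c5c(O)cc(O)cc5O)c4O)cc3O)cc(O)cc2Oc2c(O)cc(Oc3c(O)cc(O)c(-c4c(O)cc(O)cc4O)c3O)cc2O)c1 | target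

Total step count: 14.
Longest linear sequence: 10 steps (1–5, 7–9, 13, 14).

Steps most likely to fail

**Step 7.** The push–pull cyclobutenone may resist electrocyclic opening below the temperature at which the electron-rich siloxyalkyne degrades. The vinylketene may also dimerise faster than it is trapped. The fallback sets out from 10 and comes back at 19. It makes the same vinylketene 15 at ambient temperature by a photochemical Wolff rearrangement, the second-generation form of the benzannulation. Ethyl vinyl ether is lithiated (t-BuLi, THF, −78 to 0 °C) and acylated with N-methoxy-N-methylacetamide to give 3-ethoxybut-3-en-2-one F1. The lithium enolate of F1 (LiHMDS, −78 °C) is trifluoroacetylated with 2,2,2-trifluoroethyl trifluoroacetate to give 5-ethoxy-1,1,1-trifluorohex-5-ene-2,4-dione F2. Deacylative diazo transfer (MsN3, Et3N, H2O, MeCN) then gives 1-diazo-3-ethoxybut-3-en-2-one F3. Irradiation of F3 with 10 (300 nm, 1,2-dichloroethane, rt) should expel nitrogen and give 15, which is trapped as it forms. Brief warming to 80 °C carries 16, 17 and 18 on to 19.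

**Step 13.** The chelating, di-ortho-methoxy phenoxide may slow the copper cycle. The coupling would then stall after the first arm, or hydrodebromination would compete at the second site. The fallback sets out from 30 and comes back at 32. It reverses the roles of the partners and moves to an oxidative coupling at room temperature. Double bromine–lithium exchange on 30 (n-BuLi, B(OiPr)3 present, THF, −78 °C; then aq NH4Cl) gives the core bis(boronic acid) F4. F4 is joined to 22 under Chan–Lam conditions (Cu(OAc)2, pyridine, 4 Å MS, CH2Cl2, dry air, rt).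

**Step 14.** Nineteen cleavages in one pot may end incomplete, because boron phenolates precipitate early. The free polyphenol may also oxidise in air during a long purification from partly alkylated congeners. The fallback sets out from 32 and comes back at 33. It replaces direct isolation by a catch-and-release sequence. The crude BBr3 product is peracetylated without purification (Ac2O, pyridine, rt) to the target nonadecaacetate F5, a neutral, air-stable compound that can be separated on silica from under-cleaved material. That material is returned to BBr3. Pure F5 is deacetylated by Zemplén transesterification (cat. NaOMe, MeOH, argon, 0 °C; acidic ion-exchange resin) to give 33 after filtration and evaporation only.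

Further compounds
F1 | step 7 | 3-ethoxybut-3-en-2-one | C=C(OCC)C(C)=O
F2 | step 7 | 5-ethoxy-1,1,1-trifluorohex-5-ene-2,4-dione | C=C(OCC)C(=O)CC(=O)C(F)(F)F
F3 | step 7 | 1-diazo-3-ethoxybut-3-en-2-one | C=C(OCC)C(=O)C=[N+]=[N-]
F4 | step 13 | core bis(boronic acid), {[2-(3,5-dimethoxyphenoxy)-5-methoxy-1,3-phenylene]bis[oxy(3,5-dimethoxy-4,1-phenylene)]}diboronic acid | COc1cc(OC)cc(Oc2c(Oc3c(OC)cc(B(O)O)cc3OC)cc(OC)cc2Oc2c(OC)cc(B(O)O)cc2OC)c1
F5 | step 14 | target nonadecaacetate | CC(=O)Oc1cc(OC(C)=O)cc(Oc2c(Oc3c(OC(C)=O)cc(Oc4c(OC(C)=O)cc(OC(C)=O)c(-c5c(OC(C)=O)cc(OC(C)=O)cc5OC(C)=O)c4OC(C)=O)cc3OC(C)=O)cc(OC(C)=O)cc2Oc2c(OC(C)=O)cc(Oc3c(OC(C)=O)cc(OC(C)=O)c(-c4c(OC(C)=O)cc(OC(C)=O)cc4OC(C)=O)c3OC(C)=O)cc2OC(C)=O)c1
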